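## Retrosynthetic overview
1. (2S)-Naringenin 1 supplies the carbon skeleton of both halves, with all six rings and both stereocentres in place. No ring is formed in the route; only the bond between the two flavanones is made.
2. Electrophilic half: 1 gives dibromide 2. The bromine caps on C-6 and C-8 silence ring A, so 4'-OH is the only phenol that can be oxidised.
3. Nucleophilic half: 1 gives 4 (via 3) and then 5, carrying 7-OMe, 4'-OBn and an iodine cap on C-6. C-8 is then the only open electron-rich carbon.
4. Key disconnection, C-3'–C-8'': both carbons are innately nucleophilic. C-3' is inverted as the O-iodanyl phenol 6, a phenoxenium or aromatic enolonium equivalent, and C-8'' of 5 attacks it to give 7.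
5. One hydrogenolysis removes two Br, one I and the benzyl group from 7 to give target 8.

Assumption: (2S)-naringenin is bought as the single enantiomer (CAS 480-41-1, ee checked by chiral HPLC before use), and the C-3'–C-8'' axis, which has only three small ortho groups, rotates freely and is not a stereo-element of the given SMILES.

Locants: unit 1 is the naringenin half (C-2 to C-8, C-1' to C-6'). Unit 2 is the sakuranetin half (C-2'' to C-8'', C-1''' to C-6''').

## Route

Step 1
Reactants: 1 (2S)-naringenin
Product: 2 (2S)-6,8-dibromonaringenin [(2S)-6,8-dibromo-5,7-dihydroxy-2-(4-hydroxyphenyl)chroman-4-one]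
Conditions: NBS (2.05 equiv), MeCN, 0 °C to rt, dark, 1 h
Reagents that add atoms: N-bromosuccinimide, O=C1CCC(=O)N1Br
Why: Electrophilic aromatic bromination: the phloroglucinol-type ring A is far more reactive than ring B, so two equivalents of NBS fill exactly C-6 and C-8, and the neutral medium leaves the C-2 stereocentre (brought in with 1) untouched.

Step 2
Reactants: 1 (2S)-naringenin
Product: 4 (2S)-4'-O-benzylsakuranetin [(2S)-2-(4-benzyloxyphenyl)-5-hydroxy-7-methoxychroman-4-one], via (2S)-sakuranetin 3 (not isolated)
Conditions: PPh3, DIAD (1.05 equiv each), MeOH (1.0 equiv), THF, 0 °C, 2 h; then PPh3, DIAD, BnOH (1.1 equiv each), 0 °C to rt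
Reagents that add atoms: methanol, CO; benzyl alcohol, OCc1ccccc1
Why: Two Mitsunobu etherifications run one after the other follow phenol acidity (7-OH first, then 4'-OH, while the 5-OH chelated to the C-4 carbonyl stays out), and because no free base is present ring C does not open, so C-2 stays S.

Step 3
Reactants: 4 (2S)-4'-O-benzylsakuranetin
Product: 5 (2S)-4'-O-benzyl-6-iodosakuranetin [(2S)-2-(4-benzyloxyphenyl)-5-hydroxy-6-iodo-7-methoxychroman-4-one]
Conditions: NIS (1.05 equiv), DMF, rt, dark
Reagents that add atoms: N-iodosuccinimide, O=C1CCC(=O)N1I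
Why: Electrophilic aromatic iodination under neutral conditions goes ortho to the only free phenol of ring A, which is the known C-6 selectivity of 5-hydroxy-7-alkoxyflavonoids (5-O-alkyl analogues go to C-8), and it creates no stereocentre.

Step 4 (key step)
Reactants: 2 (2S)-6,8-dibromonaringenin; 5 (2S)-4'-O-benzyl-6-iodosakuranetin
Product: 7 (2S,2''S)-4'''-O-benzyl-6,8-dibromo-6''-iodo derivative of the target, via aryloxy-λ3-iodane 6 (not isolated)
Conditions: 2 and PhI(OAc)2 (1.0 equiv each) co-added over 1 h to 5 (2.0 equiv, excess recovered), (CF3)2CHOH/CH2Cl2 3:1, −10 °C, then 30 min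
Reagents that add atoms: none
Why: Proposed new method: ligand exchange of PhI(OAc)2 with the only unhindered, non-chelated phenol in the flask (4'-OH of 2) gives aryloxy-λ3-iodane 6, an aromatic enolonium (phenoxenium) equivalent in which the normally nucleophilic C-3' has become electrophilic; the only open electron-rich arene carbon present is C-8'' of 5, because C-6'' is capped by iodine, C-6 and C-8 of 2 by bromine, and 4'''-OH by benzyl; C-8'' attacks C-3' in an SN2'-type step with loss of PhI and acetate, whereas carbon attack at C-1' would build a quaternary centre next to a di-ortho-substituted ring, and capture there by acetate or solvent is reversible in the ionising fluoroalcohol; tautomerisation then restores both arenes, no stereocentre is formed, and the weakly acidic medium leaves C-2 and C-2'' untouched; the closest known reaction types are the trivalent-iodine phenol–arene oxidative cross-coupling in fluoroalcohols ("aromatic ring umpolung") and the trivalent-iodine oxidation of the 4'-hydroxyphenyl ring of unprotected flavonoids to protoflavonoids.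

Step 5
Reactants: 7 (2S,2''S)-4'''-O-benzyl-6,8-dibromo-6''-iodo derivative of the target
Product: 8 CNP0237714.1
Conditions: H2 (1 atm), Pd(OH)2/C (20 wt%), NaOAc (3.5 equiv), EtOAc/EtOH 1:1, rt; catalyst renewed once if uptake stalls
Reagents that add atoms: none
Why: Heterogeneous palladium-catalysed hydrogenolysis removes the three aryl halide caps and the benzyl ether in one operation, as in halogen-capped flavan-3-ol oligomer syntheses, while the acetate buffer keeps the medium weakly acidic so that neither flavanone ring opens and both centres stay S.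

## Compound list
1 | (2S)-naringenin | Oc1ccc([C@@H]2CC(=O)c3c(O)cc(O)cc3O2)cc1 | starting material
2 | (2S)-6,8-dibromonaringenin | Oc1ccc([C@@H]2CC(=O)c3c(O)c(Br)c(O)c(Br)c3O2)cc1 | intermediate
3 | (2S)-sakuranetin (7-O-methylnaringenin) | COc1cc(O)c2c(c1)O[C@H](c1ccc(O)cc1)CC2=O | intermediate
4 | (2S)-4'-O-benzylsakuranetin | COc1cc(O)c2c(c1)O[C@H](c1ccc(OCc3ccccc3)cc1)CC2=O | intermediate
5 | (2S)-4'-O-benzyl-6-iodosakuranetin | COc1c(I)c(O)c2c(c1)O[C@H](c1ccc(OCc3ccccc3)cc1)CC2=O | intermediate
6 | [4-((2S)-6,8-dibromo-5,7-dihydroxy-4-oxochroman-2-yl)phenoxy](phenyl)-λ3-iodanyl acetate | CC(=O)OI(c1ccccc1)Oc1ccc([C@@H]2CC(=O)c3c(O)c(Br)c(O)c(Br)c3O2)cc1 | intermediate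
7 | (2S,2''S)-4'''-O-benzyl-6,8-dibromo-6''-iodo derivative of the target | COc1c(I)c(O)c2c(c1-c1cc([C@@H]3CC(=O)c4c(O)c(Br)c(O)c(Br)c4O3)ccc1O)O[C@H](c1ccc(OCc3ccccc3)cc1)CC2=O | intermediate
8 | target | COc1cc(O)c2c(c1-c1cc([C@@H]3CC(=O)c4c(O)cc(O)cc4O3)ccc1O)O[C@H](c1ccc(O)cc1)CC2=O | target

## Step count and risks
Total step count: 5. Longest linear sequence: 4 (steps 2, 3, 4, 5).

**Most likely to fail, first: step 4.**
- Acetate or solvent may capture the activated ring B irreversibly at C-1'.
- The activated ring B may lose H-2 and end as the flavone.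
- It may couple with a second molecule of 2.
- Product 7 may be oxidised further.

The fallback sets out from 2 and comes back at 7. It separates the oxidation from the C–C bond formation. Compound 2 alone is oxidised with PhI(OAc)2 in MeOH at 0 °C. This gives the isolable para-quinol methyl ether (2S)-6,8-dibromo-5,7-dihydroxy-2-(1-methoxy-4-oxocyclohexa-2,5-dien-1-yl)chroman-4-one F1. Its C-1' carries two identical dienone arms, so it is not a stereocentre. F1 is then ionised with TfOH (5 mol%) in (CF3)2CHOH at −10 °C in the presence of 5 (1.5 equiv), with no oxidant left in the flask. C-8'' attacks C-3', alpha to the dienone carbonyl, with loss of methanol. This is the substitution mode known for quinone monoketals with electron-rich arenes. Tautomerisation then gives 7.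

**Second: step 3.** Iodine may enter partly at C-8 or on ring B, or the iodine cap may be lost by ipso attack in step 4. The fallback sets out from 4 and comes back at 8. It gives up the cap and settles the regiochemistry by separation. Compound 4 (2 equiv) is coupled with 2 under the conditions of step 4. The product is the (2S,2''S)-4'''-O-benzyl-6,8-dibromo derivative of the target, F2. Reversed-phase HPLC separates it from the C-6''-linked isomer F3. The two are told apart by HMBC from the chelated 5''-OH to a CH or a quaternary carbon. F2 is then hydrogenolysed as in step 5 to give 8.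

**Third: step 2.** The 7-OH/4'-OH discrimination in the first Mitsunobu reaction may be incomplete, and some ee may be lost through phenoxide ion pairs. The fallback sets out from 1 and comes back at 4. An acetate relay fixes the order of alkylation in place of phenol acidity.
- Compound 1 is peracetylated (Ac2O, pyridine, 0 °C) to (2S)-naringenin 4',5,7-triacetate F4.
- PhSH with catalytic imidazole in N-methylpyrrolidone at 0 °C removes only the 7-acetate, the ester para to the carbonyl group, and gives (2S)-naringenin 4',5-diacetate F5.
- The single free phenol is methylated with Me3SiCHN2 in toluene/MeOH to (2S)-sakuranetin 4',5-diacetate F6.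
- HCl in MeOH (from AcCl, 0 °C to rt) takes off both acetates to give 3, which is now isolated.
- One Mitsunobu reaction with BnOH, which can only go to 4'-OH, gives 4.

## Further compounds
F1 | step 4 | (2S)-6,8-dibromo-5,7-dihydroxy-2-(1-methoxy-4-oxocyclohexa-2,5-dien-1-yl)chroman-4-one | COC1(C=CC(=O)C=C1)[C@@H]2CC(=O)c3c(O)c(Br)c(O)c(Br)c3O2
F2 | step 3 | (2S,2''S)-4'''-O-benzyl-6,8-dibromo derivative of the target | COc1cc(O)c2c(c1-c1cc([C@@H]3CC(=O)c4c(O)c(Br)c(O)c(Br)c4O3)ccc1O)O[C@H](c1ccc(OCc3ccccc3)cc1)CC2=O
F3 | step 3 | C-6''-linked isomer of F2 | COc1cc2O[C@H](c3ccc(OCc4ccccc4)cc3)CC(=O)c2c(O)c1-c1cc([C@@H]3CC(=O)c4c(O)c(Br)c(O)c(Br)c4O3)ccc1O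
F4 | step 2 | (2S)-naringenin 4',5,7-triacetate | CC(=O)Oc1ccc([C@@H]2CC(=O)c3c(OC(C)=O)cc(OC(C)=O)cc3O2)cc1
F5 | step 2 | (2S)-naringenin 4',5-diacetate | CC(=O)Oc1ccc([C@@H]2CC(=O)c3c(OC(C)=O)cc(O)cc3O2)cc1
F6 | step 2 | (2S)-sakuranetin 4',5-diacetate | CC(=O)Oc1ccc([C@@H]2CC(=O)c3c(OC(C)=O)cc(OC)cc3O2)cc1
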